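## The problem

Target **25** is a C15 dibromo enyne built on a 2,8-dioxabicyclo[5.2.1]decane. The chain is numbered from the alkyne CH (C1) to the ethyl CH3 (C15); this numbering is used in all discussion, and bicyclic locants appear only inside systematic names. An oxolane (ring A: O–C6–C7–C8–C9) spans C7 and C9 of an oxocane (ring B: O–C7–C8–C9–C10–C11–C12–C13), so C8 is a one-atom bridge and any end-to-end closure of ring B is a medium-ring cyclisation. Six stereocentres (6R, 7S, 9S, 10S, 12S, 13R) lie on the rings. C7 and C9 are necessarily cis on ring A, the C6 chain is trans to the C7–O bond, the C10 bromide is anti to the C9–O bond, and the C12 bromide and C13 ethyl are trans, the ethyl also lying trans to C6 across the ring B oxygen. C6 and C7 are adjacent and can be set together; C7 can then dictate C9 and C10 if the C6 oxygen is delivered intramolecularly to a C9=C10 alkene, whereas C12 and C13 must be read off the shape of the finished bicycle. Both secondary bromides are β to an ether oxygen, so strong base (E2), reducing metals (β-elimination with ring opening) and ionising conditions (transannular displacement by the other ether oxygen) are to be avoided once they are present; the (E)-enyne is best made last. The enabling feature is that ring B is the seven-carbon ring C7–C13 closed by one oxygen between C7 and C13. Removing that oxygen leaves a cycloheptanone bridged by ring A, with a C13 carbonyl whose more substituted α-carbon is C7.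

## Retrosynthesis

**Enyne (25 ⇒ 24 ⇒ 23).** C1≡C2 and C3=C4 are cut: the terminal alkyne comes from the (E)-enal **24** by one-carbon homologation, and **24** from the C4 aldehyde **23** by a stabilised-ylide Wittig reaction. The neighbouring choice, iodo-olefination with divalent chromium (CrCl2) and alkynyl coupling, would expose two β-bromo ethers to a reducing metal. The forward steps must give E geometry and tolerate the bromides.

**Side-chain handle and C12 bromide (23 ⇒ 22 ⇒ 21 ⇒ 20).** The aldehyde is carried as a primary silyl ether, which leaves the C12 hydroxyl of **20** as the only free alcohol when the C12–Br bond is made. That bond is cut to a C12 alcohol with opposite configuration, so **20** needs hydroxyl cis to the C13 ethyl.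

**C13–ethyl and C12–O (20 ⇒ 19 ⇒ 18).** Both bonds are cut together back to the unsubstituted ring B enol ether **18**. Epoxidation to **19** and syn opening by an ethylalane put oxygen and ethyl on the same face, which is exactly the cis pair needed. Introducing ethyl first and hydroborating would give the trans alcohol and, after inversion, the wrong bromide. **18** has two fewer stereocentres and no ethyl group.

**Enol ether from lactone (18 ⇒ 17 ⇒ 15).** The C12=C13 enol ether is traced to lactone **15** through the acetoxy acetal **17**. This path never generates a C12 enolate, which could displace the C10 bromide to form a cyclopropane. It also never passes through a free eight-membered lactol, which could open to a hydroxy aldehyde.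

**Key disconnection (15 ⇒ 14).** The C7–O bond of ring B is cut by removing the ring oxygen, giving the oxa-bridged cycloheptanone **14**. Against closing ring B by etherification or metathesis, this replaces a medium-ring cyclisation by a one-atom expansion of a ring that is easy to make. The forward oxidation must migrate C7, not C12, and keep the C7 configuration.

**Ring A with C9 and C10 (14 ⇒ 13).** The O–C9 and C10–Br bonds are cut to the cycloheptenone aldol **13**. The tethered C6 hydroxyl can only reach C9 on its own face and bromine must add anti, so both new centres follow from C7.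

**Carbocycle (13 ⇒ 12 ⇒ 10 + 11 ⇒ 9).** A ketone enolate held in a seven-membered ring has fixed geometry and gives anti aldols through closed transition states, whereas the target needs the syn C6/C7 pair. The ring is therefore opened at C9=C10 (metathesis of dienone **12**) and at C12–C13 (butenyl Grignard **11** on Weinreb amide **10**, from imide **9**). This costs three steps over a hypothetical direct aldol on a preformed ring but buys dependable, auxiliary-controlled stereochemistry.

**C6–C7 bond (9 ⇒ 7 + 3; 7 ⇒ 4 + 5; 3 ⇒ 2 ⇒ 1).** The aldol bond is cut to imide **7** (via its boron enolate **8**) and aldehyde **3**. **7** comes from oxazolidinone **4** and acid chloride **5** (via **6**); **3** comes from diol **1** through **2**. Only commercial materials remain.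

## Roads not taken

**Alternative 1:** The cut is the ring A O–C9 bond, made from a carbohydrate. A pyranoside carrying an equatorial 2-triflate is heated in methanol; the ring oxygen displaces the triflate with inversion, contracting the pyranose to the oxolane **A1** and releasing C10 as a dimethyl acetal.
- Merits: C6, C7 and C9 come from the chiral pool with no induction step, the displacement is stereospecific, and C10 emerges as a masked aldehyde.
- Weak points: only ring A is made. Ring B still has to be closed as an eight-membered ether, C10, C12 and C13 must be set on an open chain, and the benzyl ethers must be removed before any bromide or unsaturation is present.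
- Comparison: **A1** is better on absolute stereochemistry of ring A, which is bought rather than induced. The chosen plan sets against this that its two ring-forming steps do more: step 8 delivers ring A, C9, C10 and the C10 bromide at once, and step 9 gives ring B without a medium-ring closure.

**Alternative 2:** The cut is C11–C12. SmI2 reduces a C11 bromide next to a C10 ketone to a samarium enolate that adds to a C12 aldehyde, closing ring B on ring A to give keto alcohol **A2**.
- Merits: this type of closure is among the more reliable for medium rings, it forms a C–C bond, it leaves oxygen at C10 and C12 where the bromides go, and the C13 ethyl centre is brought in before cyclisation, so no facial question arises there. In that respect it is better than steps 10–12 of the chosen route.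
- Weak points: the precursor needs the C7–O–C13 ether between two secondary carbons, with C13 α to an aldehyde and therefore epimerisable. The C10 ketone must then be reduced selectively, and two inverting brominations are needed on the hindered bicycle.
- Comparison: the chosen plan needs one such bromination, since its C10 bromide arrives with guaranteed anti geometry in step 8, and it needs no intermolecular ether synthesis.

**Alternative 3:** The cut is C6–C7. Bu3SnH/Et3B generates the C7 α-alkoxy radical from a selenoacetal of a preformed ring B; it adds 5-exo to a β-alkoxyacrylate on the C9 oxygen and bridges ring B to give ester **A3**.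
- Merits: such cyclisations are mild and dependable, and the C4 ester is one reduction away from the aldehyde, a shorter side-chain endgame than steps 14–15 here.
- Weak points: the whole difficulty of ring B, with C9, C10, C12 and C13 and a C7 acetal, is pushed into the precursor. The C6 configuration depends on the acrylate rotamer, two silyl ethers must later become bromides with inversion, and tin and selenium are used stoichiometrically.
- Comparison: **A3** wins on side-chain economy. The chosen plan sets against it that ring B comes from a seven-membered carbocycle made in two bond-forming steps, and that only one late substitution is needed.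

Key step: step 9

Assumption: in the bicyclic intermediates the face of ring B turned away from the ring A oxygen bridge is taken as the more accessible one; step 12 relies on attack from that face and step 13 on displacement from the opposite face.

## Route

Step 1
Reactants: 1 propane-1,3-diol
Product: 2 3-[(tert-butyldiphenylsilyl)oxy]propan-1-ol
Conditions: TBDPSCl (0.33 equiv), imidazole, CH2Cl2, 0 °C → rt, 1 in threefold excess
Reagents that add atoms: tert-butyl(chloro)diphenylsilane, CC(C)(C)[Si](Cl)(c1ccccc1)c1ccccc1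
Why: Silyl ether formation; with the symmetric diol in excess the mono-ether should predominate, and diol and bis-ether are removed by extraction and chromatography.

Step 2
Reactants: 2 3-[(tert-butyldiphenylsilyl)oxy]propan-1-ol
Product: 3 3-[(tert-butyldiphenylsilyl)oxy]propanal
Conditions: TEMPO (10 mol%), PhI(OAc)2, CH2Cl2, rt
Reagents that add atoms: none
Why: Nitroxyl-catalysed oxidation of a primary alcohol stops at the aldehyde under nearly neutral conditions, so the β-silyloxy aldehyde is not exposed to base that would eliminate silanol.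

Step 3
Reactants: 4 (4S)-4-benzyl-1,3-oxazolidin-2-one; 5 pent-4-enoyl chloride
Product: 7 (4S)-4-benzyl-3-(pent-4-enoyl)-1,3-oxazolidin-2-one, via N-lithio oxazolidinone 6 (not isolated)
Conditions: n-BuLi, THF, −78 °C; then 5, −78 → 0 °C
Reagents that add atoms: none
Why: N-Acylation of the lithiated Evans auxiliary by an acid chloride; the auxiliary stereocentre is not involved.

Step 4
Reactants: 7 (4S)-4-benzyl-3-(pent-4-enoyl)-1,3-oxazolidin-2-one; 3 3-[(tert-butyldiphenylsilyl)oxy]propanal
Product: 9 (4S)-4-benzyl-3-[(2S,3R)-5-[(tert-butyldiphenylsilyl)oxy]-3-hydroxy-2-(prop-2-en-1-yl)pentanoyl]-1,3-oxazolidin-2-one, via dibutylboron Z-enolate 8 (not isolated)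
Conditions: n-Bu2BOTf, i-Pr2NEt, CH2Cl2, 0 °C; then 3, −78 → 0 °C; then pH 7 buffer, MeOH, 30% H2O2, 0 °C
Reagents that add atoms: none
Why: Evans syn aldol: the Z boron enolate reacts through a chair Zimmerman–Traxler transition state on the face away from the benzyl group, setting C7 (S) and C6 (R) together. This syn pair is what later places the C6 chain trans to the C7–O bond on ring A.

Step 5
Reactants: 9 (4S)-4-benzyl-3-[(2S,3R)-5-[(tert-butyldiphenylsilyl)oxy]-3-hydroxy-2-(prop-2-en-1-yl)pentanoyl]-1,3-oxazolidin-2-one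
Product: 10 (2S,3R)-5-[(tert-butyldiphenylsilyl)oxy]-3-hydroxy-N-methoxy-N-methyl-2-(prop-2-en-1-yl)pentanamide
Conditions: MeNHOMe·HCl, AlMe3, CH2Cl2, −20 → 0 °C
Reagents that add atoms: N,O-dimethylhydroxylamine hydrochloride, CNOC.Cl
Why: Weinreb transamidation with the aluminium amide formed in the flask; the β-alkoxide directs attack to the exocyclic carbonyl, releasing the auxiliary without touching C6 or C7.

Step 6
Reactants: 10 (2S,3R)-5-[(tert-butyldiphenylsilyl)oxy]-3-hydroxy-N-methoxy-N-methyl-2-(prop-2-en-1-yl)pentanamide; 11 but-3-en-1-ylmagnesium bromide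
Product: 12 (4S)-4-[(1R)-3-[(tert-butyldiphenylsilyl)oxy]-1-hydroxypropyl]nona-1,8-dien-5-one
Conditions: 11 (3 equiv), THF, −78 → 0 °C; then pH 7 phosphate buffer
Reagents that add atoms: none
Why: Weinreb ketone synthesis: the chelated tetrahedral adduct stops at the ketone stage. One equivalent of 11 is consumed by the hydroxyl, and the cold magnesium aldolate should not undergo retro-aldol cleavage.

Step 7
Reactants: 12 (4S)-4-[(1R)-3-[(tert-butyldiphenylsilyl)oxy]-1-hydroxypropyl]nona-1,8-dien-5-one
Product: 13 (2S)-2-[(1R)-3-[(tert-butyldiphenylsilyl)oxy]-1-hydroxypropyl]cyclohept-4-en-1-one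
Conditions: second-generation Grubbs catalyst (H2IMes)(PCy3)Cl2Ru=CHPh (3 mol%), CH2Cl2 (5 mM), 40 °C
Reagents that add atoms: none
Why: Ring-closing olefin metathesis of a 1,8-diene to a seven-membered cis-cycloalkene with loss of ethene; it forms C9=C10 and tolerates the free hydroxyl and the ketone.

Step 8
Reactants: 13 (2S)-2-[(1R)-3-[(tert-butyldiphenylsilyl)oxy]-1-hydroxypropyl]cyclohept-4-en-1-one
Product: 14 (1S,5S,6S,8R)-5-bromo-8-{2-[(tert-butyldiphenylsilyl)oxy]ethyl}-7-oxabicyclo[4.2.1]nonan-2-one
Conditions: NBS, MeCN, −20 → 0 °C, dark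
Reagents that add atoms: N-bromosuccinimide, O=C1CCC(=O)N1Br
Why: Bromoetherification closing ring A in the 5-exo mode: the tethered C6 hydroxyl can open the C9=C10 bromonium ion only at C9 and only on the face of the C7–C6 bond, and bromine adds anti. C7 thus fixes C9 (S, cis bridge) and C10 (S).

Step 9
Reactants: 14 (1S,5S,6S,8R)-5-bromo-8-{2-[(tert-butyldiphenylsilyl)oxy]ethyl}-7-oxabicyclo[4.2.1]nonan-2-one
Product: 15 (1S,6S,7S,9R)-6-bromo-9-{2-[(tert-butyldiphenylsilyl)oxy]ethyl}-2,8-dioxabicyclo[5.2.1]decan-3-one
Conditions: mCPBA, CH2Cl2, 0 °C → rt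
Reagents that add atoms: 3-chloroperoxybenzoic acid, OOC(=O)c1cccc(Cl)c1
Why: Baeyer–Villiger oxidation: the peracid adds to the C13 carbonyl to give the peroxy hemiketal, and the α-carbon that best carries positive charge shifts to oxygen as the carboxylate leaves. The closest known reaction type is the peracid expansion of 2-substituted cycloheptanones to eight-membered lactones, established for oxocane natural products. Ring B is not closed end to end; it arises by a 1,2-shift that enlarges the existing seven-membered carbocycle by one oxygen, so the penalties of an eight-membered cyclisation do not arise. No new stereocentre is formed: C7 migrates with retention, so the 7S configuration from step 4 becomes that of the C7–O bond, and C6, C9 and C10 are untouched. The selectivity needed is migration of C7 over C12; C7 is secondary and C12 primary, and although the β-oxygen on C6 lowers the aptitude of C7 somewhat, the difference in substitution should dominate. The bromide, the silyl ether and the oxolane are inert to peracid, and no alkene remains to be epoxidised.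

Step 10
Reactants: 15 (1S,6S,7S,9R)-6-bromo-9-{2-[(tert-butyldiphenylsilyl)oxy]ethyl}-2,8-dioxabicyclo[5.2.1]decan-3-one
Product: 17 (1S,6S,7S,9R)-6-bromo-9-{2-[(tert-butyldiphenylsilyl)oxy]ethyl}-2,8-dioxabicyclo[5.2.1]decan-3-yl acetate (both C3 epimers), via diisobutylaluminium hemiacetal 16 (not isolated)
Conditions: i-Bu2AlH, CH2Cl2, −78 °C; then pyridine, DMAP, Ac2O, −78 → −20 °C
Reagents that add atoms: acetic anhydride, CC(=O)OC(C)=O
Why: Reductive acetylation of a lactone: the tetrahedral aluminium hemiacetal is acylated cold before it can collapse, so the eight-membered ring cannot open to a hydroxy aldehyde and over-reduction is avoided. The new acetal centre at C13 forms as a mixture that converges in step 11.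

Step 11
Reactants: 17 (1S,6S,7S,9R)-6-bromo-9-{2-[(tert-butyldiphenylsilyl)oxy]ethyl}-2,8-dioxabicyclo[5.2.1]decan-3-yl acetate
Product: 18 (1S,3Z,6S,7S,9R)-6-bromo-9-{2-[(tert-butyldiphenylsilyl)oxy]ethyl}-2,8-dioxabicyclo[5.2.1]dec-3-ene
Conditions: Me3SiOTf, i-Pr2NEt, CH2Cl2, −78 → 0 °C
Reagents that add atoms: none
Why: Silyl triflate–amine elimination of an acetal to an enol ether: the acetate ionises to the C13 oxocarbenium ion and the hindered amine removes a C12 proton, the only β-hydrogen available. No enolate is formed, so C12 cannot displace the C10 bromide.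

Step 12
Reactants: 18 (1S,3Z,6S,7S,9R)-6-bromo-9-{2-[(tert-butyldiphenylsilyl)oxy]ethyl}-2,8-dioxabicyclo[5.2.1]dec-3-ene
Product: 20 (1S,3R,4R,6S,7S,9R)-6-bromo-9-{2-[(tert-butyldiphenylsilyl)oxy]ethyl}-3-ethyl-2,8-dioxabicyclo[5.2.1]decan-4-ol, via enol ether epoxide 19 (not isolated)
Conditions: DMDO, acetone/CH2Cl2, −78 → 0 °C; evaporate; then AlEt3, CH2Cl2, −78 → 0 °C
Reagents that add atoms: dimethyldioxirane, CC1(C)OO1; triethylaluminium, CC[Al](CC)CC
Why: Epoxidation of a cyclic enol ether followed by trialkylaluminium opening of the acetal epoxide (C-glycoside-type formation). DMDO should attack the C12=C13 face away from the ring A oxygen bridge, and AlEt3 bound to the epoxide oxygen should deliver ethyl to C13 on that same face, giving C13 (R) with the C12 hydroxyl cis to ethyl.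

Step 13
Reactants: 20 (1S,3R,4R,6S,7S,9R)-6-bromo-9-{2-[(tert-butyldiphenylsilyl)oxy]ethyl}-3-ethyl-2,8-dioxabicyclo[5.2.1]decan-4-ol
Product: 21 tert-butyl{2-[(1S,3R,4S,6S,7S,9R)-4,6-dibromo-3-ethyl-2,8-dioxabicyclo[5.2.1]decan-9-yl]ethoxy}diphenylsilane
Conditions: CBr4, P(n-Oct)3, toluene, 70 °C
Reagents that add atoms: carbon tetrabromide, BrC(Br)(Br)Br
Why: Appel-type deoxybromination: bromide displaces the alkoxyphosphonium group at C12 by SN2 with inversion, turning the cis hydroxy/ethyl pair into the trans bromo/ethyl pair (12S). The non-ionising solvent is chosen to disfavour transannular participation.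

Step 14
Reactants: 21 tert-butyl{2-[(1S,3R,4S,6S,7S,9R)-4,6-dibromo-3-ethyl-2,8-dioxabicyclo[5.2.1]decan-9-yl]ethoxy}diphenylsilane
Product: 22 2-[(1S,3R,4S,6S,7S,9R)-4,6-dibromo-3-ethyl-2,8-dioxabicyclo[5.2.1]decan-9-yl]ethan-1-ol
Conditions: HF·pyridine, THF, 0 °C → rt
Reagents that add atoms: none
Why: Fluoride cleavage of the silyl ether under acidic, non-basic conditions, so neither secondary bromide meets a base capable of E2 elimination.

Step 15
Reactants: 22 2-[(1S,3R,4S,6S,7S,9R)-4,6-dibromo-3-ethyl-2,8-dioxabicyclo[5.2.1]decan-9-yl]ethan-1-ol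
Product: 23 [(1S,3R,4S,6S,7S,9R)-4,6-dibromo-3-ethyl-2,8-dioxabicyclo[5.2.1]decan-9-yl]acetaldehyde
Conditions: Dess–Martin periodinane, CH2Cl2, 0 °C → rt
Reagents that add atoms: none
Why: Dess–Martin oxidation of a primary alcohol to the aldehyde under neutral conditions; the β-alkoxy aldehyde is used at once without chromatography on basic media.

Step 16
Reactants: 23 [(1S,3R,4S,6S,7S,9R)-4,6-dibromo-3-ethyl-2,8-dioxabicyclo[5.2.1]decan-9-yl]acetaldehyde
Product: 24 (2E)-4-[(1S,3R,4S,6S,7S,9R)-4,6-dibromo-3-ethyl-2,8-dioxabicyclo[5.2.1]decan-9-yl]but-2-enal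
Conditions: Ph3P=CHCHO, toluene, 80 °C
Reagents that add atoms: (triphenylphosphoranylidene)acetaldehyde, O=CC=P(c1ccccc1)(c1ccccc1)c1ccccc1
Why: Wittig olefination with the stabilised formylmethylene ylide should give the E enal (C3=C4) selectively; the ylide is too weakly basic to eliminate the ring A oxygen or the bromides.

Step 17
Reactants: 24 (2E)-4-[(1S,3R,4S,6S,7S,9R)-4,6-dibromo-3-ethyl-2,8-dioxabicyclo[5.2.1]decan-9-yl]but-2-enal
Product: 25 (1S,3R,4S,6S,7S,9R)-4,6-dibromo-3-ethyl-9-[(2E)-pent-2-en-4-yn-1-yl]-2,8-dioxabicyclo[5.2.1]decane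
Conditions: Me3SiCHN2, LiN(i-Pr)2, THF, −78 → 0 °C
Reagents that add atoms: (trimethylsilyl)diazomethane, C[Si](C)(C)C=[N+]=[N-]
Why: Colvin rearrangement: 1,2-addition of lithiated trimethylsilyldiazomethane, loss of silanolate and of N2 give an alkylidene carbene whose 1,2-hydrogen shift forms the terminal alkyne with the E alkene intact. The base is consumed at −78 °C, where the secondary bromides should not eliminate.

## Compound list

1 | propane-1,3-diol | OCCCO | starting material
2 | 3-[(tert-butyldiphenylsilyl)oxy]propan-1-ol | OCCCO[Si](c1ccccc1)(c1ccccc1)C(C)(C)C | intermediate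
3 | 3-[(tert-butyldiphenylsilyl)oxy]propanal | O=CCCO[Si](c1ccccc1)(c1ccccc1)C(C)(C)C | intermediate
4 | (4S)-4-benzyl-1,3-oxazolidin-2-one | O=C1N[C@@H](Cc2ccccc2)CO1 | starting material
5 | pent-4-enoyl chloride | C=CCCC(Cl)=O | starting material
6 | lithium (4S)-4-benzyl-2-oxo-1,3-oxazolidin-3-ide | [Li]N1[C@@H](Cc2ccccc2)COC1=O | intermediate
7 | (4S)-4-benzyl-3-(pent-4-enoyl)-1,3-oxazolidin-2-one | C=CCCC(=O)N1[C@@H](Cc2ccccc2)COC1=O | intermediate
8 | (4S)-4-benzyl-3-[(1Z)-1-[(dibutylboranyl)oxy]penta-1,4-dien-1-yl]-1,3-oxazolidin-2-one | C=CC/C=C(\OB(CCCC)CCCC)N1[C@@H](Cc2ccccc2)COC1=O | intermediate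
9 | (4S)-4-benzyl-3-[(2S,3R)-5-[(tert-butyldiphenylsilyl)oxy]-3-hydroxy-2-(prop-2-en-1-yl)pentanoyl]-1,3-oxazolidin-2-one | C=CC[C@H](C(=O)N1[C@@H](Cc2ccccc2)COC1=O)[C@H](O)CCO[Si](c1ccccc1)(c1ccccc1)C(C)(C)C | intermediate
10 | (2S,3R)-5-[(tert-butyldiphenylsilyl)oxy]-3-hydroxy-N-methoxy-N-methyl-2-(prop-2-en-1-yl)pentanamide | C=CC[C@H](C(=O)N(C)OC)[C@H](O)CCO[Si](c1ccccc1)(c1ccccc1)C(C)(C)C | intermediate
11 | but-3-en-1-ylmagnesium bromide | C=CCC[Mg]Br | starting material
12 | (4S)-4-[(1R)-3-[(tert-butyldiphenylsilyl)oxy]-1-hydroxypropyl]nona-1,8-dien-5-one | C=CC[C@H](C(=O)CCC=C)[C@H](O)CCO[Si](c1ccccc1)(c1ccccc1)C(C)(C)C | intermediate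
13 | (2S)-2-[(1R)-3-[(tert-butyldiphenylsilyl)oxy]-1-hydroxypropyl]cyclohept-4-en-1-one | O=C1CCC=CC[C@H]1[C@H](O)CCO[Si](c2ccccc2)(c2ccccc2)C(C)(C)C | intermediate
14 | (1S,5S,6S,8R)-5-bromo-8-{2-[(tert-butyldiphenylsilyl)oxy]ethyl}-7-oxabicyclo[4.2.1]nonan-2-one | CC(C)(C)[Si](c1ccccc1)(c1ccccc1)OCC[C@H]1O[C@H]2C[C@@H]1C(=O)CC[C@@H]2Br | intermediate
15 | (1S,6S,7S,9R)-6-bromo-9-{2-[(tert-butyldiphenylsilyl)oxy]ethyl}-2,8-dioxabicyclo[5.2.1]decan-3-one | CC(C)(C)[Si](c1ccccc1)(c1ccccc1)OCC[C@H]1O[C@H]2C[C@@H]1OC(=O)CC[C@@H]2Br | intermediate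
16 | {[(1S,6S,7S,9R)-6-bromo-9-{2-[(tert-butyldiphenylsilyl)oxy]ethyl}-2,8-dioxabicyclo[5.2.1]decan-3-yl]oxy}bis(2-methylpropyl)alumane (C3 epimers) | CC(C)(C)[Si](c1ccccc1)(c1ccccc1)OCC[C@H]1O[C@H]2C[C@@H]1OC(O[Al](CC(C)C)CC(C)C)CC[C@@H]2Br | intermediate
17 | (1S,6S,7S,9R)-6-bromo-9-{2-[(tert-butyldiphenylsilyl)oxy]ethyl}-2,8-dioxabicyclo[5.2.1]decan-3-yl acetate (C3 epimers) | CC(C)(C)[Si](c1ccccc1)(c1ccccc1)OCC[C@H]1O[C@H]2C[C@@H]1OC(OC(C)=O)CC[C@@H]2Br | intermediate
18 | (1S,3Z,6S,7S,9R)-6-bromo-9-{2-[(tert-butyldiphenylsilyl)oxy]ethyl}-2,8-dioxabicyclo[5.2.1]dec-3-ene | CC(C)(C)[Si](c1ccccc1)(c1ccccc1)OCC[C@H]1O[C@H]2C[C@@H]1O/C=C\C[C@@H]2Br | intermediate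
19 | (1S,3S,4R,6S,7S,9R)-6-bromo-9-{2-[(tert-butyldiphenylsilyl)oxy]ethyl}-3,4-epoxy-2,8-dioxabicyclo[5.2.1]decane (epoxide oxygen on the face of ring B away from the ring A oxygen bridge) | CC(C)(C)[Si](c1ccccc1)(c1ccccc1)OCC[C@H]1O[C@H]2C[C@@H]1O[C@@H]3O[C@@H]3C[C@@H]2Br | intermediate
20 | (1S,3R,4R,6S,7S,9R)-6-bromo-9-{2-[(tert-butyldiphenylsilyl)oxy]ethyl}-3-ethyl-2,8-dioxabicyclo[5.2.1]decan-4-ol | CC(C)(C)[Si](c1ccccc1)(c1ccccc1)OCC[C@H]1O[C@H]2C[C@@H]1O[C@H](CC)[C@H](O)C[C@@H]2Br | intermediate
21 | tert-butyl{2-[(1S,3R,4S,6S,7S,9R)-4,6-dibromo-3-ethyl-2,8-dioxabicyclo[5.2.1]decan-9-yl]ethoxy}diphenylsilane | CC(C)(C)[Si](c1ccccc1)(c1ccccc1)OCC[C@H]1O[C@H]2C[C@@H]1O[C@H](CC)[C@@H](Br)C[C@@H]2Br | intermediate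
22 | 2-[(1S,3R,4S,6S,7S,9R)-4,6-dibromo-3-ethyl-2,8-dioxabicyclo[5.2.1]decan-9-yl]ethan-1-ol | OCC[C@H]1O[C@H]2C[C@@H]1O[C@H](CC)[C@@H](Br)C[C@@H]2Br | intermediate
23 | [(1S,3R,4S,6S,7S,9R)-4,6-dibromo-3-ethyl-2,8-dioxabicyclo[5.2.1]decan-9-yl]acetaldehyde | O=CC[C@H]1O[C@H]2C[C@@H]1O[C@H](CC)[C@@H](Br)C[C@@H]2Br | intermediate
24 | (2E)-4-[(1S,3R,4S,6S,7S,9R)-4,6-dibromo-3-ethyl-2,8-dioxabicyclo[5.2.1]decan-9-yl]but-2-enal | O=C/C=C/C[C@H]1O[C@H]2C[C@@H]1O[C@H](CC)[C@@H](Br)C[C@@H]2Br | intermediate
25 | (1S,3R,4S,6S,7S,9R)-4,6-dibromo-3-ethyl-9-[(2E)-pent-2-en-4-yn-1-yl]-2,8-dioxabicyclo[5.2.1]decane | C#C/C=C/C[C@H]1O[C@H]2C[C@@H]1O[C@H](CC)[C@@H](Br)C[C@@H]2Br | target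

## Step count and least certain steps

Total step count: 17. Longest linear sequence: 16 steps (steps 1, 2 and 4–17, from propane-1,3-diol); the branch from 4 and 5 runs 15 steps.

**Step 9 (key step).** The most likely failure is competing migration of C12, or a stalled oxidation. The ring A oxygen on C6 is β to C7 and weakens its ability to carry charge in the shift, and the bridged ketone is hindered toward peracid addition. A stronger peracid such as CF3CO3H is the first adjustment of conditions. The fallback blocks C12 and sets out from 14: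
- Me3SiOTf/Et3N gives the only accessible silyl enol ether (C7 is a bridgehead), (1S,5S,6S,8R)-5-bromo-8-{2-[(tert-butyldiphenylsilyl)oxy]ethyl}-2-[(trimethylsilyl)oxy]-7-oxabicyclo[4.2.1]non-2-ene F1.
- N-Chlorosuccinimide converts it into the α-chloro ketone (1S,5S,6S,8R)-5-bromo-8-{2-[(tert-butyldiphenylsilyl)oxy]ethyl}-3-chloro-7-oxabicyclo[4.2.1]nonan-2-one F2, whose chlorine-bearing carbon is a very poor migrating group.
- Peracid oxidation then gives, by C7 migration alone, (1S,6S,7S,9R)-6-bromo-9-{2-[(tert-butyldiphenylsilyl)oxy]ethyl}-4-chloro-2,8-dioxabicyclo[5.2.1]decan-3-one F3.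
- SmI2/MeOH in THF at −78 °C removes the α-chlorine (the unactivated C10 bromide is not reduced without a polar co-solvent), and the route is rejoined at 15.

**Step 11.** The most likely failure is ionisation without clean deprotonation: the eight-membered oxocarbenium ion is recaptured, hydrolysed on work-up to a ring-opened hydroxy aldehyde, or intercepted transannularly by the ring A oxygen. The fallback avoids the cation and sets out from 15. KN(SiMe3)2 is added to the lactone with PhNTf2 already present in THF/HMPA at −78 °C, so that the C12 enolate is triflated before it can displace the C10 bromide. This gives the ketene acetal triflate (1S,6S,7S,9R)-6-bromo-9-{2-[(tert-butyldiphenylsilyl)oxy]ethyl}-2,8-dioxabicyclo[5.2.1]dec-3-en-3-yl trifluoromethanesulfonate F4. Reduction with Bu3SnH, LiCl and Pd(PPh3)4 (zerovalent palladium) replaces the triflate by hydrogen and rejoins the route at 18.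

**Step 12.** The most likely failure is loss of stereocontrol in the two-stage addition. Either ring B, being mobile, is epoxidised on both faces, or AlEt3 opens 19 with β-hydride transfer or without internal delivery because the oxocarbenium–aluminate pair is long-lived. The fallback changes the carbon transfer; it does not correct a wrong epoxidation face. It sets out from 18 through the same epoxide 19 and uses Me2AlC≡CSiMe3 (from lithium trimethylsilylacetylide and Me2AlCl), whose alkynyl ligand transfers preferentially, cannot deliver hydride and should open such epoxides syn. This gives (1S,3R,4R,6S,7S,9R)-6-bromo-9-{2-[(tert-butyldiphenylsilyl)oxy]ethyl}-3-[(trimethylsilyl)ethynyl]-2,8-dioxabicyclo[5.2.1]decan-4-ol F5. K2CO3/MeOH removes silicon to give (1S,3R,4R,6S,7S,9R)-6-bromo-9-{2-[(tert-butyldiphenylsilyl)oxy]ethyl}-3-ethynyl-2,8-dioxabicyclo[5.2.1]decan-4-ol F6. Hydrogenation over PtO2 in EtOAc saturates the alkyne to the ethyl group and rejoins the route at 20.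

**Step 13.** The most likely failure is transannular participation. The ring A oxygen lies on the face from which bromide must enter, so its attack on the activated C12 (bridged oxonium ion, then bromide with net retention or ring transposition) or E2 loss toward C11 can compete with direct displacement at 70 °C. The fallback separates activation from displacement and sets out from 20. ClCH2SO2Cl/pyridine at 0 °C gives (1S,3R,4R,6S,7S,9R)-6-bromo-9-{2-[(tert-butyldiphenylsilyl)oxy]ethyl}-3-ethyl-2,8-dioxabicyclo[5.2.1]decan-4-yl chloromethanesulfonate F7. This leaving group is reactive enough to be displaced by Bu4NBr at or below room temperature, where bimolecular attack by soluble bromide should outrun ionisation; the route is rejoined at 21.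

## Further compounds

F1 | step 9 | (1S,5S,6S,8R)-5-bromo-8-{2-[(tert-butyldiphenylsilyl)oxy]ethyl}-2-[(trimethylsilyl)oxy]-7-oxabicyclo[4.2.1]non-2-ene | CC(C)(C)[Si](c1ccccc1)(c1ccccc1)OCC[C@H]1O[C@H]2C[C@@H]1C(O[Si](C)(C)C)=CC[C@@H]2Br
F2 | step 9 | (1S,5S,6S,8R)-5-bromo-8-{2-[(tert-butyldiphenylsilyl)oxy]ethyl}-3-chloro-7-oxabicyclo[4.2.1]nonan-2-one (C3 epimers) | CC(C)(C)[Si](c1ccccc1)(c1ccccc1)OCC[C@H]1O[C@H]2C[C@@H]1C(=O)C(Cl)C[C@@H]2Br
F3 | step 9 | (1S,6S,7S,9R)-6-bromo-9-{2-[(tert-butyldiphenylsilyl)oxy]ethyl}-4-chloro-2,8-dioxabicyclo[5.2.1]decan-3-one (C4 epimers) | CC(C)(C)[Si](c1ccccc1)(c1ccccc1)OCC[C@H]1O[C@H]2C[C@@H]1OC(=O)C(Cl)C[C@@H]2Br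
F4 | step 11 | (1S,6S,7S,9R)-6-bromo-9-{2-[(tert-butyldiphenylsilyl)oxy]ethyl}-2,8-dioxabicyclo[5.2.1]dec-3-en-3-yl trifluoromethanesulfonate (endocyclic cis double bond) | CC(C)(C)[Si](c1ccccc1)(c1ccccc1)OCC[C@H]1O[C@H]2C[C@@H]1O/C(OS(=O)(=O)C(F)(F)F)=C\C[C@@H]2Br
F5 | step 12 | (1S,3R,4R,6S,7S,9R)-6-bromo-9-{2-[(tert-butyldiphenylsilyl)oxy]ethyl}-3-[(trimethylsilyl)ethynyl]-2,8-dioxabicyclo[5.2.1]decan-4-ol | CC(C)(C)[Si](c1ccccc1)(c1ccccc1)OCC[C@H]1O[C@H]2C[C@@H]1O[C@H](C#C[Si](C)(C)C)[C@H](O)C[C@@H]2Br
F6 | step 12 | (1S,3R,4R,6S,7S,9R)-6-bromo-9-{2-[(tert-butyldiphenylsilyl)oxy]ethyl}-3-ethynyl-2,8-dioxabicyclo[5.2.1]decan-4-ol | CC(C)(C)[Si](c1ccccc1)(c1ccccc1)OCC[C@H]1O[C@H]2C[C@@H]1O[C@H](C#C)[C@H](O)C[C@@H]2Br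
F7 | step 13 | (1S,3R,4R,6S,7S,9R)-6-bromo-9-{2-[(tert-butyldiphenylsilyl)oxy]ethyl}-3-ethyl-2,8-dioxabicyclo[5.2.1]decan-4-yl chloromethanesulfonate | CC(C)(C)[Si](c1ccccc1)(c1ccccc1)OCC[C@H]1O[C@H]2C[C@@H]1O[C@H](CC)[C@H](OS(=O)(=O)CCl)C[C@@H]2Br
A1 | alternative 1 | 2,5-anhydro-4,6-di-O-benzyl-3-deoxy-D-arabino-hexose dimethyl acetal | c1ccccc1COC[C@H]2O[C@H](C(OC)OC)C[C@@H]2OCc3ccccc3
A2 | alternative 2 | (1S,3R,4R,7S,9R)-3-ethyl-4-hydroxy-9-(prop-2-en-1-yl)-2,8-dioxabicyclo[5.2.1]decan-6-one | C=CC[C@H]1O[C@H]2C[C@@H]1O[C@H](CC)[C@H](O)CC2=O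
A3 | alternative 3 | ethyl [(1S,3R,4R,6R,7S,9R)-4,6-bis[(tert-butyldimethylsilyl)oxy]-3-ethyl-2,8-dioxabicyclo[5.2.1]decan-9-yl]acetate | CCOC(=O)C[C@H]1O[C@H]2C[C@@H]1O[C@H](CC)[C@H](O[Si](C)(C)C(C)(C)C)C[C@H]2O[Si](C)(C)C(C)(C)C
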